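Step 1 turns each E into one G and no step of the scheme consumes G, so cE + cG stays at 1.0 mM while the two trade places.

    Z + E → G + Q (k1 = 0.0055 L mol⁻¹ s⁻¹)
    Z + G → Q + G, rate k2*[G]*[Z] (k2 = 0.57 L mol⁻¹ s⁻¹)
    D + Z → D.Z (k3 = 0.0040 L mol⁻¹ s⁻¹)

| setting | Friday's | Tuesday's | Sunday's |
|---|---|---|---|
| Z | 0.10 M (in portions, 2) | 0.10 M (in portions, 2) | 0.10 M (in portions, 2) |
| D | 0.0500 M | 0.0800 M | 0.120 M |
| E | 1.0 mM | 1.0 mM | 1.0 mM |
| time | 1.5 h | 1.5 h | 1.5 h |
| remark | the portions of Z follow each other after 50 min, the first at the start | the portions of Z follow each other after 50 min, the first at the start | the portions of Z follow each other after 50 min, the first at the start |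

- "hardly changes" means that all values lie within two and a half points (for a concentration: within two and a half percent of the largest)
- run time (Friday's): 1.5 h

- amount of Q at the end, in percent of the Z charged for Friday's, Tuesday's, Sunday's, in this order
- how the row runs (falls all the way / hardly changes / rises all the way / rises, then falls / falls, then rises)

- Step 2 takes Z to Q at k2·cG·cZ and step 3 takes it to D.Z at k3·cD·cZ, while step 1 adds one Q for each E started. The factor cZ cancels from their ratio, so the portions of Z enter this split, k2·cG/(k3·cD), a selectivity factor, through cG and cD and not directly. On a repeat, cG and cD are the pair to watch.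
- The bench rule freezes both: every E counts as started and D stays at its charge, which gives the frozen split S = k2·(cE at charge)/(k3·cD at charge), 2.85 for Friday's flask, 1.78 for Tuesday's and 1.19 for Sunday's.
- Read as S/(1+S), the frozen split sends 74.0%, 64.0% and 54.3% of the Z used into Q. The row should therefore fall from Friday's to Sunday's, since the frozen split is larger on Friday than on Tuesday and larger on Tuesday than on Sunday.
- The rule stops at the ratio k1/k3 = 1.38: under the same cZ, E falls as a fraction of its own charge faster than D does, but by this small factor, so the two run down together and neither freeze holds. At the start cG is zero while cD stands at its charge, so the early split lies under S.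
- Later cG rises and cD falls, and both push the split up. This reckoning commits to the order of the flasks and to shares below the frozen ones, and it gives no row of Q.
- The forecast reads 47.9%, 38.7%, 29.5% and falls all the way, on the grounds: “More D scavenges Z while G is still building up, so the yield falls steadily”.
- The flask gives 47.8%, 38.8%, 29.5%, falls all the way, with Q at 63.0% of the Z used on Friday and 34.7% on Sunday, less than the frozen shares. At 1.50 h Friday's flask uses Z for Q 4.4 times as fast as for D.Z, which is S multiplied by cG as 67.8% of the charged E and divided by the 44% of D left. Sunday's flask at 1.50 h, with cG at 5.74 × 10⁻⁴ M and 54% of D left, has by the same reckoning a split of 1.27.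

The numbers of this flask are invented; the flask was simulated.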